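## Retrosynthetic overview

1. Shimalactone B ⇒ the cyclopentanone ring of the oxabicyclo[2.2.1]heptane is closed last: methyl cuprate 1,4‑addition to a 4‑alkenyl butenolide sets the quaternary C–Me, and the enolate is acylated by a side‑chain Weinreb amide.
2. 4‑Alkenyl butenolide ⇒ sp2–sp2 Negishi coupling of a tetronate triflate (γ‑lactone ring and two stereocentres from dimethyl (S)‑malate) with an alkenylalane made by carboalumination of a cyclobutyl alkyne.
3. Cyclobutyl alkyne ⇒ tricyclic lactone by reduction, epimerisation next to the carbonyl and one‑carbon homologation.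
4. Tricyclic lactone ⇒ mesitylene + enantioenriched butenolide by dearomative ortho [2+2] photocycloaddition; cyclobutane and 1,3,5‑trimethylcyclohexa‑1,3‑diene form in one step and the three arene methyls land where the target has them.
5. Ring order: butenolide → cyclobutane + cyclohexadiene (from the arene) → lactone opened → tetronate γ‑lactone attached → cyclopentanone.

Assumption: atom labels C1–C20 follow the shimalactone chain (C1 lactone C=O, C2–C6 oxabicycle, C7=C8, C9/C10/C15/C16 cyclobutane, C11–C14 diene, C17 carbinol, C18=C19), and (S,S)‑ProPhenol is taken to give the (17R)‑carbinol (its mirror image is used if the sense is opposite).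

## Route

Step 1
Reactants: 1 (E)-2-methylbut-2-enal; 2 methyl propiolate
Product: 3 methyl (4R,5E)-4-hydroxy-5-methylhept-2-yn-5-enoate
Conditions: Me2Zn (3 equiv), (S,S)-ProPhenol (20 mol %), Ph3PO (40 mol %), toluene, 4 °C; aq NH4Cl
Reagents that add atoms: none
Why: Trost asymmetric alkynylation – the catalyst formed from Me2Zn and ProPhenol adds the zinc acetylide of the propiolate to one face of the enal (enals are the best substrates), setting C17 (R) by catalyst control.

Step 2
Reactants: 3 methyl (4R,5E)-4-hydroxy-5-methylhept-2-yn-5-enoate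
Product: 4 (5R)-5-[(2E)-but-2-en-2-yl]-4-methylfuran-2(5H)-one
Conditions: Me2CuLi (2.5 equiv), THF, −78 °C; aq NH4Cl, −78 °C → rt
Reagents that add atoms: lithium dimethylcuprate, [Li+].C[Cu-]C
Why: syn‑carbocupration (conjugate addition) puts the methyl on the β‑carbon and leaves ester and carbinol cis, so the (Z)-hydroxy enoate lactonises on work‑up to the butenolide; C17 is untouched.

Step 3
Reactants: 4 (5R)-5-[(2E)-but-2-en-2-yl]-4-methylfuran-2(5H)-one; 5 mesitylene
Product: 6 (5R)-5-[(2E)-but-2-en-2-yl]-1,6,8,10-tetramethyl-4-oxatricyclo[5.4.0.0^{2,6}]undeca-8,10-dien-3-one (cis-anti-cis; lactone exo; butenyl anti to the cyclobutane)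
Conditions: hν (254 nm, quartz), 4 (0.03 M) in degassed mesitylene as solvent, 15 °C, to ca. 60% conversion (4 recycled)
Reagents that add atoms: none
Why: Proposed new method: intermolecular dearomative ortho [2+2] photocycloaddition of an alkylbenzene to a butenolide. Singlet‑excited mesitylene (it absorbs nearly all the light as solvent, which also shields the diene product) forms a polar exciplex with the electron‑poor enoate, a donor–acceptor regime (electron transfer estimated near thermoneutral) that favours ortho over meta addition, and this collapses across one of the six equivalent C(Me)–C(H) bonds. The fully substituted β‑carbon C16 bonds to the arene CH (C15) and the α‑CH C9 to the arene C–Me (C10), which avoids a quaternary–quaternary bond. The arene adds anti to the C17 butenyl group, as alkenes do with 5‑substituted furan‑2(5H)-ones. It is expected to add exo (lactone away from the six‑membered ring), by analogy with the ortho adducts of benzene with cyclic acceptors. This fixes C10, C15 and C16 as in the target; C9 is corrected in step 4. Closest known reaction types: arene–alkene ortho photocycloaddition of acceptor alkenes (acrylonitrile, maleic anhydride) to benzene, toluene and anisole, and alkene [2+2] photocycloaddition to chiral butenolides.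

Step 4
Reactants: 6 (5R)-5-[(2E)-but-2-en-2-yl]-1,6,8,10-tetramethyl-4-oxatricyclo[5.4.0.0^{2,6}]undeca-8,10-dien-3-one
Product: 9 (1R,2E)-1-(8-ethynyl-1,3,5,7-tetramethylbicyclo[4.2.0]octa-2,4-dien-7-yl)-2-methylbut-2-en-1-ol (ethynyl endo and trans to the carbinol side chain), via lactol 7 (not isolated), via trans-hydroxy aldehyde 8 (not isolated)
Conditions: i-Bu2AlH (1.1 equiv), CH2Cl2, −78 °C; MeOH, K2CO3 (3 equiv), 40 °C, 2 h; then dimethyl (1-diazo-2-oxopropyl)phosphonate (1.5 equiv), rt
Reagents that add atoms: dimethyl (1-diazo-2-oxopropyl)phosphonate, COP(=O)(OC)C(=[N+]=[N-])C(C)=O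
Why: lactone → lactol reduction, then base equilibration: the open γ‑hydroxy aldehyde epimerises at C9 to put the formyl group trans to the bulky C17 substituent and away from the C10 methyl; this trans aldehyde cannot re‑close to a lactol and is drained by Seyferth–Gilbert homologation (Ohira–Bestmann reagent) to the terminal alkyne.

Step 5
Reactants: 10 dimethyl (S)-malate
Product: 11 dimethyl (2S,3R)-2-hydroxy-3-methylbutanedioate
Conditions: LiN(i-Pr)2 (2.2 equiv), THF, −78 → −20 °C; MeI, −78 → 0 °C; AcOH
Reagents that add atoms: iodomethane, CI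
Why: Fráter–Seebach alkylation – the chelated alkoxide–enolate dianion is methylated anti to the alkoxide (dr about 9:1), fixing C4 (R) next to the chiral‑pool centre C5 (S).

Step 6
Reactants: 11 dimethyl (2S,3R)-2-hydroxy-3-methylbutanedioate
Product: 12 dimethyl (2S,3R)-3-methyl-2-(propanoyloxy)butanedioate
Conditions: EtCOCl, pyridine, DMAP (cat.), CH2Cl2, 0 °C → rt
Reagents that add atoms: propanoyl chloride, CCC(Cl)=O
Why: DMAP‑catalysed O‑acylation of the secondary alcohol; no stereocentre is touched.

Step 7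
Reactants: 12 dimethyl (2S,3R)-3-methyl-2-(propanoyloxy)butanedioate
Product: 13 methyl (2R)-2-[(2S)-3-hydroxy-4-methyl-5-oxo-2,5-dihydrofuran-2-yl]propanoate
Conditions: LiN(SiMe3)2 (2.2 equiv), THF, −78 → 0 °C; 1 M HCl
Reagents that add atoms: none
Why: Lacey–Dieckmann condensation – kinetic enolisation of the unhindered propanoyl CH2 and 5‑exo attack on the adjacent α‑acyloxy ester give the tetronate anion as a thermodynamic sink, leaving C4 and C5 intact.

Step 8
Reactants: 13 methyl (2R)-2-[(2S)-3-hydroxy-4-methyl-5-oxo-2,5-dihydrofuran-2-yl]propanoate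
Product: 14 (2R)-2-[(2S)-3-hydroxy-4-methyl-5-oxo-2,5-dihydrofuran-2-yl]-N-methoxy-N-methylpropanamide
Conditions: MeNHOMe·HCl (2 equiv), i-PrMgCl (5 equiv), THF, −20 → 0 °C
Reagents that add atoms: N,O-dimethylhydroxylamine hydrochloride, Cl.CNOC
Why: ester → Weinreb amide with the chloromagnesium amide, the tetronic acid being masked in situ as its magnesium tetronate; the amide is the acyl donor for step 11.

Step 9
Reactants: 14 (2R)-2-[(2S)-3-hydroxy-4-methyl-5-oxo-2,5-dihydrofuran-2-yl]-N-methoxy-N-methylpropanamide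
Product: 15 (2S)-2-{(2R)-1-[methoxy(methyl)amino]-1-oxopropan-2-yl}-4-methyl-5-oxo-2,5-dihydrofuran-3-yl trifluoromethanesulfonate
Conditions: Tf2O, i-Pr2NEt, CH2Cl2, −78 °C
Reagents that add atoms: trifluoromethanesulfonic anhydride, O=S(=O)(OS(=O)(=O)C(F)(F)F)C(F)(F)F
Why: O‑sulfonylation of the tetronic acid enol gives the vinylogous acyl triflate, a standard cross‑coupling electrophile.

Step 10
Reactants: 9 (1R,2E)-1-(8-ethynyl-1,3,5,7-tetramethylbicyclo[4.2.0]octa-2,4-dien-7-yl)-2-methylbut-2-en-1-ol; 15 tetronate triflate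
Product: 17 (2R)-2-[(2S)-3-{(1E)-2-[7-((1R,2E)-1-hydroxy-2-methylbut-2-en-1-yl)-1,3,5,7-tetramethylbicyclo[4.2.0]octa-2,4-dien-8-yl]prop-1-en-1-yl}-4-methyl-5-oxo-2,5-dihydrofuran-2-yl]-N-methoxy-N-methylpropanamide, via alkenylalane 16 (not isolated)
Conditions: Me3Al (3 equiv), Cp2ZrCl2 (0.25 equiv), ClCH2CH2Cl, 0 °C → rt; volatiles removed; 15, Pd(PPh3)4 (5 mol %), ZnCl2 (20 mol %), THF, rt; aq potassium sodium tartrate
Reagents that add atoms: trimethylaluminium, C[Al](C)C
Why: Negishi carboalumination adds Me–Al syn across the terminal alkyne (Me to C8, Al to C7, E geometry), and the alkenylalane couples with retention with the triflate under zerovalent palladium/zinc catalysis (Negishi coupling); the C6–C7 bond is made between two sp2 carbons, so no cation or radical is generated next to the cyclobutane.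

Step 11
Reactants: 17 4-alkenyl butenolide Weinreb amide
Product: 20 shimalactone B, via lithium enolate 18 (not isolated), via chelated hemiaminal 19 (not isolated)
Conditions: Me2CuLi (4 equiv), Et2O, −78 → −30 °C; aq NH4Cl, −78 °C → rt
Reagents that add atoms: lithium dimethylcuprate, [Li+].C[Cu-]C
Why: cuprate 1,4‑addition to the 5‑substituted butenolide occurs anti to the C5 side chain (Me trans, alkenyl cis to C4), setting quaternary C6; the lactone enolate is then acylated on the side‑chain face by the Weinreb amide (Dieckmann‑type), which sets C2 and closes the cyclopentanone, and the lithium N,O‑chelate releases the ketone only on cold quench so that no base meets the β‑keto lactone.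

## Compound list

1 | (E)-2-methylbut-2-enal (tiglic aldehyde) | C/C=C(\C)C=O | starting material
2 | methyl propiolate | C#CC(=O)OC | starting material
3 | methyl (4R,5E)-4-hydroxy-5-methylhept-2-yn-5-enoate | C/C=C(\C)[C@@H](O)C#CC(=O)OC | intermediate
4 | (5R)-5-[(2E)-but-2-en-2-yl]-4-methylfuran-2(5H)-one | C/C=C(\C)[C@H]1OC(=O)C=C1C | intermediate
5 | mesitylene (1,3,5-trimethylbenzene) | Cc1cc(C)cc(C)c1 | starting material
6 | exo photoadduct: γ‑lactone cis‑fused to cyclobutane cis‑fused to 1,3,5‑trimethylcyclohexa‑1,3‑diene; lactone C=O (C8) on C9, lactone O–C17 on C16; C10‑Me and C15‑H on the lactone face; (17R) | C/C=C(\C)[C@H]1OC(=O)[C@@H]2[C@@]3(C)C=C(C)C=C(C)[C@H]3[C@]12C | intermediate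
7 | lactol of 6 (C8 hemiacetal, anomers) | C/C=C(\C)[C@H]1OC(O)[C@@H]2[C@@]3(C)C=C(C)C=C(C)[C@H]3[C@]12C | intermediate (not isolated)
8 | 7-[(1R,2E)-1-hydroxy-2-methylbut-2-en-1-yl]-1,3,5,7-tetramethylbicyclo[4.2.0]octa-2,4-diene-8-carbaldehyde (CHO endo, trans to the side chain) | C/C=C(\C)[C@@H](O)[C@@]1(C)[C@@H]2C(C)=CC(C)=C[C@]2(C)[C@@H]1C=O | intermediate (not isolated)
9 | (1R,2E)-1-(8-ethynyl-1,3,5,7-tetramethylbicyclo[4.2.0]octa-2,4-dien-7-yl)-2-methylbut-2-en-1-ol (cis ring fusion; side chain exo; ethynyl endo) | C/C=C(\C)[C@@H](O)[C@@]1(C)[C@@H]2C(C)=CC(C)=C[C@]2(C)[C@@H]1C#C | intermediate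
10 | dimethyl (S)-malate | COC(=O)[C@@H](O)CC(=O)OC | starting material
11 | dimethyl (2S,3R)-2-hydroxy-3-methylbutanedioate | COC(=O)[C@@H](O)[C@@H](C)C(=O)OC | intermediate
12 | dimethyl (2S,3R)-3-methyl-2-(propanoyloxy)butanedioate | COC(=O)[C@@H](OC(=O)CC)[C@@H](C)C(=O)OC | intermediate
13 | methyl (2R)-2-[(2S)-3-hydroxy-4-methyl-5-oxo-2,5-dihydrofuran-2-yl]propanoate | COC(=O)[C@H](C)[C@@H]1OC(=O)C(C)=C1O | intermediate
14 | (2R)-2-[(2S)-3-hydroxy-4-methyl-5-oxo-2,5-dihydrofuran-2-yl]-N-methoxy-N-methylpropanamide | CON(C)C(=O)[C@H](C)[C@@H]1OC(=O)C(C)=C1O | intermediate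
15 | (2S)-2-{(2R)-1-[methoxy(methyl)amino]-1-oxopropan-2-yl}-4-methyl-5-oxo-2,5-dihydrofuran-3-yl trifluoromethanesulfonate | CON(C)C(=O)[C@H](C)[C@@H]1OC(=O)C(C)=C1OS(=O)(=O)C(F)(F)F | intermediate
16 | (E)-alkenyl(dimethyl)alane of 9, C17–O–AlMe2 | C/C=C(\C)[C@@H](O[Al](C)C)[C@@]1(C)[C@@H]2C(C)=CC(C)=C[C@]2(C)[C@@H]1/C(C)=C/[Al](C)C | intermediate (not isolated)
17 | 4‑alkenyl butenolide Weinreb amide (C6–C7 coupled, 7E; C5 S, C4 R, C17 R) | C/C=C(\C)[C@@H](O)[C@@]1(C)[C@@H]2C(C)=CC(C)=C[C@]2(C)[C@@H]1/C(C)=C/C1=C(C)C(=O)O[C@H]1[C@@H](C)C(=O)N(C)OC | intermediate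
18 | dilithium lactone enolate/C17 alkoxide after Me addition at C6 | [Li+].[Li+].C/C=C(\C)[C@@H]([O-])[C@@]1(C)[C@@H]2C(C)=CC(C)=C[C@]2(C)[C@@H]1/C(C)=C/[C@@]1(C)C(C)=C([O-])O[C@H]1[C@@H](C)C(=O)N(C)OC | intermediate (not isolated)
19 | chelated tetrahedral N,O‑hemiaminal alkoxide at C3 (bicycle closed) | [Li+].[Li+].C/C=C(\C)[C@@H]([O-])[C@@]1(C)[C@@H]2C(C)=CC(C)=C[C@]2(C)[C@@H]1/C(C)=C/[C@]1(C)[C@H]2OC(=O)[C@]1(C)C([O-])(N(C)OC)[C@@H]2C | intermediate (not isolated)
20 | shimalactone B | C/C=C(\C)[C@@H](O)[C@@]1(C)[C@@H]2C(C)=CC(C)=C[C@]2(C)[C@@H]1/C(C)=C/[C@]1(C)[C@H]2OC(=O)[C@]1(C)C(=O)[C@@H]2C | target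

## Step count and risks

Total: 11 steps. Longest linear sequence: 7 steps (5 → 6 → 7 → 8 → 9 → 10 → 11); the arene branch is 6 steps (1–4, 10, 11).

The three steps most likely to fail:

**Step 3 (dearomative photocycloaddition).** Risks are low quantum yield, the endo mode (which would invert C10 and C15), meta addition or reaction at the butenyl alkene, and secondary photolysis of the diene. The fallback sets out from 4 and returns at 6, building the cyclohexadiene thermally instead. Acetone‑sensitised [2+2] photocycloaddition of 4 with propyne (300 nm, −40 °C; anti to the butenyl group, methyl‑bearing alkyne carbon on C9) gives the cyclobutene lactone F1. Heating F1 with commercial 4,6‑dimethyl‑2H‑pyran‑2‑one (xylene, 150 °C, sealed tube) gives, by Diels–Alder addition to the convex face with the cyclobutene C–Me bonding to the unsubstituted pyranone terminus, the bridged lactone F2. F2 loses CO2 in the same pot (retro‑[4+2]) to give 6.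

**Step 4 (C9 epimerisation and homologation in one pot).** The cis lactol may be drained faster than it epimerises, giving the cis alkynol. The fallback sets out from 6 and returns at 9. MeNHOMe·HCl/i‑PrMgCl opens the lactone and t‑BuMe2SiOTf/2,6‑lutidine caps C17–OH in the same pot, giving the silyl ether Weinreb amide F3. i‑Bu2AlH and then DBU give the trans silyloxy aldehyde F4; no lactol is possible, so the epimerisation is a plain thermodynamic equilibration. Ohira–Bestmann homologation gives the silyl alkyne F5, and Bu4NF returns 9.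

**Step 11 (cuprate addition to a tetrasubstituted dienyl butenolide and ring closure to a strained bicycle).** The addition may be sluggish or go 1,6, and the acylation may not proceed from the copper/lithium enolate. The fallback sets out from 17 and returns at 20, separating the two events. Me3SiCl‑accelerated 1,4‑addition (MeMgBr, CuBr·SMe2 cat., Me3SiCl, THF, −78 °C) and aqueous work‑up give the saturated lactone F6 (C2 epimers, irrelevant). LiN(SiMe3)2 (2.2 equiv, THF, −78 °C) then removes only the lactone α‑H, the amide α‑H being far less acidic, and the enolate is acylated by the Weinreb amide to give 20 after cold quench.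

## Further compounds

F1 | step 3 | cyclobutene lactone: (1R)-1-[(2E)-but-2-en-2-yl]-5,6-dimethyl-2-oxabicyclo[3.2.0]hept-6-en-3-one type adduct (cyclobutene C–Me on C9 side, cis‑fused, butenyl anti) | C/C=C(\C)[C@H]1OC(=O)[C@@H]2C(C)=C[C@]12C
F2 | step 3 | bridged lactone (Diels–Alder adduct of F1 with 4,6-dimethyl-2H-pyran-2-one, before loss of CO2) | C/C=C(\C)[C@H]1OC(=O)[C@@H]2[C@@]3(C)C4C(=O)OC(C)(C=C4C)[C@H]3[C@]12C
F3 | step 4 | silyl ether Weinreb amide (cis, C17–OSi(t-Bu)Me2, C9–C(=O)N(OMe)Me) | C/C=C(\C)[C@@H](O[Si](C)(C)C(C)(C)C)[C@@]1(C)[C@@H]2C(C)=CC(C)=C[C@]2(C)[C@H]1C(=O)N(C)OC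
F4 | step 4 | trans silyloxy aldehyde (C9 epimerised) | C/C=C(\C)[C@@H](O[Si](C)(C)C(C)(C)C)[C@@]1(C)[C@@H]2C(C)=CC(C)=C[C@]2(C)[C@@H]1C=O
F5 | step 4 | silyl alkyne (tert-butyldimethylsilyl ether of 9) | C/C=C(\C)[C@@H](O[Si](C)(C)C(C)(C)C)[C@@]1(C)[C@@H]2C(C)=CC(C)=C[C@]2(C)[C@@H]1C#C
F6 | step 11 | saturated lactone (conjugate adduct of 17, C6 quaternary, C2–H epimers) | C/C=C(\C)[C@@H](O)[C@@]1(C)[C@@H]2C(C)=CC(C)=C[C@]2(C)[C@@H]1/C(C)=C/[C@@]1(C)C(C)C(=O)O[C@H]1[C@@H](C)C(=O)N(C)OC
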